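The route rests on the C3a–C4 bond of the tetrahydrofuran ring that carries the endo aryl group (C3a, C4, O5, C6, C6a): a tertiary alcohol beside a benzylic ether carbon is what remains when an acetal carbon moves from oxygen to the neighbouring carbon. The precursor is therefore a trans-fused veratrylidene acetal (a 1,3-dioxane) spanning the α-hydroxyl and β-hydroxymethyl groups of a γ-aryl butyrolactone made from dimethyl (R)-malate. Ionisation of this acetal within the lactone silyl ketene acetal contracts the dioxane to the tetrahydrofuran, creating the C–C bond, the tertiary carbinol, the cis ring fusion and the endo aryl centre in one operation, and erasing two stereocentres on the way.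

Key step: step 5

Remark: target atoms are numbered as in 1H,3H-furo[3,4-c]furan (C1 exo-aryl carbon, O2, C3, C3a carbinol, C4 endo-aryl carbon, O5, C6, C6a). Dimethyl (R)-malate and veratraldehyde are taken as commercial.

Step 1
Reactants: 1 dimethyl (R)-malate; 2 3,4-dimethoxybenzaldehyde (veratraldehyde)
Product: 5 methyl (2R,3R,4R)-2-(3,4-dimethoxyphenyl)-4-hydroxy-5-oxooxolane-3-carboxylate, via dilithium enolate-alkoxide 3 (not isolated), via dilithium aldolate 4 (not isolated)
Conditions: LDA (2.2 equiv), THF, −78 to −20 °C; 2, −78 °C; AcOH; then TFA, CH2Cl2, rt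
Reagents that add atoms: none
Why: Fráter–Seebach-type aldol addition: the lithium-chelated alkoxide-enolate 3 should take up the aldehyde on the face anti to the C2 oxygen, which sets the future ring-fusion CH, and TFA then lactonises 4 while reversible ionisation of the electron-rich benzylic C–O bond should settle the carbinol centre trans to the ester.

Step 2
Reactants: 5 methyl (2R,3R,4R)-2-(3,4-dimethoxyphenyl)-4-hydroxy-5-oxooxolane-3-carboxylate
Product: 7 (2R,3R,4R)-2-(3,4-dimethoxyphenyl)-4-hydroxy-5-oxooxolane-3-carboxylic acid, via dilithium dicarboxylate 6 (not isolated)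
Conditions: LiOH·H2O (3 equiv), THF/H2O, 0 °C; then 2 M HCl to pH 1, rt
Reagents that add atoms: lithium hydroxide, [Li+].[OH-]
Why: Saponification cleaves ester and lactone to dicarboxylate 6, and acidification recloses the only γ-lactone available (benzylic hydroxyl onto the α-hydroxy carboxyl group), so the β-carboxyl group emerges free with no stereocentre touched.

Step 3
Reactants: 7 (2R,3R,4R)-2-(3,4-dimethoxyphenyl)-4-hydroxy-5-oxooxolane-3-carboxylic acid
Product: 8 (3R,4R,5R)-5-(3,4-dimethoxyphenyl)-3-hydroxy-4-(hydroxymethyl)oxolan-2-one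
Conditions: BH3·SMe2 (3 equiv), THF, 0 °C to rt; MeOH
Reagents that add atoms: none
Why: Chemoselective borane reduction: the free acid is reduced through its acyloxyborane far faster than the lactone, so only the β-carboxyl group becomes the hydroxymethyl group.

Step 4
Reactants: 8 (3R,4R,5R)-5-(3,4-dimethoxyphenyl)-3-hydroxy-4-(hydroxymethyl)oxolan-2-one; 2 3,4-dimethoxybenzaldehyde
Product: 10 (2R,4aS,5R,7aR)-2,5-bis(3,4-dimethoxyphenyl)tetrahydro-4H-furo[3,4-d][1,3]dioxin-7(5H)-one, via veratraldehyde dimethyl acetal 9 (not isolated)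
Conditions: 2, HC(OMe)3, CSA (cat.), CH2Cl2, rt; then 8, 5 Å MS, 40 °C
Reagents that add atoms: none
Why: Acid-catalysed transacetalisation of the 1,3-diol under thermodynamic control should give the trans-fused 1,3-dioxane with the aryl group equatorial at the new acetal centre, a centre that step 5 erases again.

Step 5
Reactants: 10 (2R,4aS,5R,7aR)-2,5-bis(3,4-dimethoxyphenyl)tetrahydro-4H-furo[3,4-d][1,3]dioxin-7(5H)-one
Product: 13 (3R,3aS,6R,6aS)-3,6-bis(3,4-dimethoxyphenyl)-6a-hydroxytetrahydro-1H,3H-furo[3,4-c]furan-1-one, via silyl ketene acetal 11 (not isolated), via trimethylsilyl ether 12 (not isolated)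
Conditions: TMSOTf (1.2 equiv), i-Pr2NEt (1.3 equiv), CH2Cl2, 0 °C; then TMSOTf (0.4 equiv), −78 °C; 1 M HCl, THF, 0 °C
Reagents that add atoms: none
Why: Soft enolisation gives silyl ketene acetal 11; the extra TMSOTf then silylates the acetal oxygen O1 (numbering of 10), the C2–O1 bond ionises to an (E)-aryl oxocarbenium ion that stays tethered through O3–C4, the electron-rich α-carbon C7a attacks its carbon, and loss of the silyl group from the lactone-derived cation gives 12, so the acetal carbon has moved from O1 to C7a and the 1,3-dioxane has become the 2-aryl-3-siloxytetrahydrofuran. The closest known reactions are the TMSOTf-mediated Mukaiyama-type addition of silyl ketene acetals to acetals and the Petasis–Ferrier and dihydro-1,3-dioxepin O-to-C ring contractions, which run through the same oxocarbenium/enol pair. The tetrahydrofuran closes in the 5-(enolexo)-endo-trig mode at the oxocarbenium carbon that those rearrangements also use. The carbinol centre is controlled by the tether, since C4 can deliver the cation only to the face of C7a on which it stands, which forces the cis ring fusion with the oxygen on the convex face whatever the configurations of C2 and C7a in 10 (both are erased), whereas an external electrophile would add anti to C4. The benzylic centre should form with the aryl group endo (cis to the lactone carbonyl carbon) under kinetic control, the usual outcome of oxocarbenium–enol ether closures to this bicycle, and the exo transition state is further burdened by the silyloxy group on C7a. The step needs C-attack through C7a and not C7, secured by the two oxygen donors on C7, and it needs the endo benzylic ether to survive, secured by the amine buffer, the substoichiometric free TMSOTf and −78 °C.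

Step 6
Reactants: 13 (3R,3aS,6R,6aS)-3,6-bis(3,4-dimethoxyphenyl)-6a-hydroxytetrahydro-1H,3H-furo[3,4-c]furan-1-one
Product: 14 (2R,3R,4S)-2-(3,4-dimethoxyphenyl)-4-[(R)-(3,4-dimethoxyphenyl)(hydroxy)methyl]-3-(hydroxymethyl)oxolan-3-ol
Conditions: LiAlH4, THF, 0 °C; H2O/aq NaOH work-up
Reagents that add atoms: none
Why: Hydride reduction of the lactone to the primary and benzylic alcohols should touch neither the benzylic ether of the new ring nor any stereocentre.

Step 7
Reactants: 14 (2R,3R,4S)-2-(3,4-dimethoxyphenyl)-4-[(R)-(3,4-dimethoxyphenyl)(hydroxy)methyl]-3-(hydroxymethyl)oxolan-3-ol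
Product: 16 (1R,3aR,4R,6aS)-1,4-bis(3,4-dimethoxyphenyl)tetrahydro-1H,3H-furo[3,4-c]furan-3a(4H)-ol, via primary mesylate 15 (not isolated)
Conditions: MsCl (1.1 equiv), pyridine, 0 °C to rt
Reagents that add atoms: none
Why: Selective sulfonylation of the primary hydroxyl is followed by a 5-exo-tet Williamson closure by the benzylic hydroxyl, which keeps its configuration because its C–O bond is not broken, under basic conditions in which the endo aryl ether cannot epimerise.

Compound list
1 | dimethyl (R)-malate | COC(=O)[C@H](O)CC(=O)OC | starting material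
2 | 3,4-dimethoxybenzaldehyde (veratraldehyde) | COc1ccc(C=O)cc1OC | starting material
3 | dilithium enolate-alkoxide of dimethyl (R)-malate | [Li+].[Li+].COC(=O)[C@H]([O-])C=C([O-])OC | intermediate
4 | dilithium bis-alkoxide of dimethyl (2R,3S)-2-hydroxy-3-[(R)-(3,4-dimethoxyphenyl)(hydroxy)methyl]butanedioate (expected with its carbinol epimer) | [Li+].[Li+].COC(=O)[C@H]([O-])[C@@H](C(=O)OC)[C@H](c1ccc(OC)c(OC)c1)[O-] | intermediate
5 | methyl (2R,3R,4R)-2-(3,4-dimethoxyphenyl)-4-hydroxy-5-oxooxolane-3-carboxylate | O=C1[C@H](O)[C@@H](C(=O)OC)[C@H](c2ccc(OC)c(OC)c2)O1 | intermediate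
6 | dilithium (2R,3S)-2-hydroxy-3-[(R)-(3,4-dimethoxyphenyl)(hydroxy)methyl]butanedioate | [Li+].[Li+].[O-]C(=O)[C@H](O)[C@@H](C([O-])=O)[C@H](c1ccc(OC)c(OC)c1)O | intermediate
7 | (2R,3R,4R)-2-(3,4-dimethoxyphenyl)-4-hydroxy-5-oxooxolane-3-carboxylic acid | O=C1[C@H](O)[C@@H](C(=O)O)[C@H](c2ccc(OC)c(OC)c2)O1 | intermediate
8 | (3R,4R,5R)-5-(3,4-dimethoxyphenyl)-3-hydroxy-4-(hydroxymethyl)oxolan-2-one | O=C1[C@H](O)[C@@H](CO)[C@H](c2ccc(OC)c(OC)c2)O1 | intermediate
9 | 4-(dimethoxymethyl)-1,2-dimethoxybenzene (veratraldehyde dimethyl acetal) | COC(OC)c1ccc(OC)c(OC)c1 | intermediate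
10 | (2R,4aS,5R,7aR)-2,5-bis(3,4-dimethoxyphenyl)tetrahydro-4H-furo[3,4-d][1,3]dioxin-7(5H)-one (trans-fused veratrylidene acetal of 8) | O=C1[C@@H]2O[C@H](c3ccc(OC)c(OC)c3)OC[C@H]2[C@H](c4ccc(OC)c(OC)c4)O1 | intermediate
11 | (2R,4aS,5R)-2,5-bis(3,4-dimethoxyphenyl)-7-(trimethylsilyloxy)-4a,5-dihydro-4H-furo[3,4-d][1,3]dioxine (silyl ketene acetal of 10) | C[Si](C)(C)OC1=C2O[C@H](c3ccc(OC)c(OC)c3)OC[C@H]2[C@H](c4ccc(OC)c(OC)c4)O1 | intermediate
12 | (3R,3aS,6R,6aS)-3,6-bis(3,4-dimethoxyphenyl)-6a-(trimethylsilyloxy)tetrahydro-1H,3H-furo[3,4-c]furan-1-one | COc1ccc([C@H]2OC[C@H]3[C@H](c4ccc(OC)c(OC)c4)OC(=O)[C@@]23O[Si](C)(C)C)cc1OC | intermediate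
13 | (3R,3aS,6R,6aS)-3,6-bis(3,4-dimethoxyphenyl)-6a-hydroxytetrahydro-1H,3H-furo[3,4-c]furan-1-one | COc1ccc([C@H]2OC[C@H]3[C@H](c4ccc(OC)c(OC)c4)OC(=O)[C@@]23O)cc1OC | intermediate
14 | (2R,3R,4S)-2-(3,4-dimethoxyphenyl)-4-[(R)-(3,4-dimethoxyphenyl)(hydroxy)methyl]-3-(hydroxymethyl)oxolan-3-ol | COc1ccc([C@H]2OC[C@@H]([C@@H](O)c3ccc(OC)c(OC)c3)[C@@]2(O)CO)cc1OC | intermediate
15 | [(2R,3R,4S)-2-(3,4-dimethoxyphenyl)-4-[(R)-(3,4-dimethoxyphenyl)(hydroxy)methyl]-3-hydroxyoxolan-3-yl]methyl methanesulfonate | COc1ccc([C@H]2OC[C@@H]([C@@H](O)c3ccc(OC)c(OC)c3)[C@@]2(O)COS(C)(=O)=O)cc1OC | intermediate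
16 | (1R,3aR,4R,6aS)-1,4-bis(3,4-dimethoxyphenyl)tetrahydro-1H,3H-furo[3,4-c]furan-3a(4H)-ol | COc1ccc([C@H]2OC[C@H]3[C@H](c4ccc(OC)c(OC)c4)OC[C@@]23O)cc1OC | target

Total step count: 7. Longest linear sequence: 7 steps (1 → 5 → 7 → 8 → 10 → 13 → 14 → 16).

Steps most likely to fail

Step 5. The acetal may ionise only at the more basic O3, which forms no C–C bond. The strained 5-endo closure may be slow enough for the silyl ketene acetal to be lost by protodesilylation. Closure may also run through the exo transition state and give the C6 epimer. The fallback sets out from 10 and comes back at 13, and moves the same bond formation into the anionic manifold. LDA (THF, −78 to 0 °C) gives the lithium enolate of 10, and its [1,2]-Wittig rearrangement (homolysis of the acetal C2–O1 bond and recombination at C7a, again a contraction of the 1,3-dioxane to the tetrahydrofuran) should keep the configuration of the migrating acetal carbon. From the equatorial aryl acetal this is expected to give the exo-aryl compound (3R,3aS,6S,6aS)-3,6-bis(3,4-dimethoxyphenyl)-6a-hydroxytetrahydro-1H,3H-furo[3,4-c]furan-1-one F1. Its ether-type benzylic C–H bond (the lactone-type one is deactivated by the acyloxy group) is oxidised with DDQ in wet CH2Cl2 to the cyclic hemiketal (3R,3aS,6S,6aS)-3,6-bis(3,4-dimethoxyphenyl)-6,6a-dihydroxytetrahydro-1H,3H-furo[3,4-c]furan-1-one F2. Ionic hydrogenation (Et3SiH, BF3·OEt2, CH2Cl2, −78 °C) should then deliver hydride to the convex face of the aryl oxocarbenium ion, which places the aryl group endo and gives 13. The same DDQ/silane pair would also correct exo epimer formed in step 5 itself.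

Step 1. Facial selectivity of the enolate addition may be incomplete, and retro-aldol cleavage or elimination may compete during the acid equilibration; either would erode the diastereomeric and hence the enantiomeric purity of everything downstream. The fallback sets out from 2 and comes back at 8, and sets the benzylic centre first by catalysis instead of relaying it from malate. Zinc-ProPhenol alkynylation of 2 with methyl propiolate (Et2Zn, toluene) should give methyl (S)-4-(3,4-dimethoxyphenyl)-4-hydroxybut-2-ynoate F3. Semihydrogenation (H2, Pd/CaCO3 poisoned with Pb(OAc)2, quinoline) and acid lactonisation (PPTS) give (R)-5-(3,4-dimethoxyphenyl)furan-2(5H)-one F4. Conjugate addition of vinylmagnesium bromide (CuBr·SMe2 cat., TMSCl, THF, −78 °C) anti to the aryl group, followed by oxidation of the resulting silyl ketene acetal with dimethyldioxirane anti to the vinyl group, should give (3R,4R,5R)-5-(3,4-dimethoxyphenyl)-4-ethenyl-3-hydroxyoxolan-2-one F5. Ozonolysis with NaBH4 work-up (CH2Cl2/MeOH, −78 to −40 °C) turns the vinyl group into the hydroxymethyl group of 8.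

Step 4. The equilibrium may disfavour the strained trans-fused dioxane, and the acid may move the lactone acyl group to the primary hydroxyl, which would divert the diol into an isomeric acetal. The fallback sets out from 8 and comes back at 10, and closes the acetal oxidatively and irreversibly. The primary hydroxyl is alkylated selectively through the dibutylstannylene acetal (Bu2SnO, toluene, reflux; then 3,4-dimethoxybenzyl bromide, CsF, DMF) to give (3R,4R,5R)-4-{[(3,4-dimethoxyphenyl)methoxy]methyl}-5-(3,4-dimethoxyphenyl)-3-hydroxyoxolan-2-one F6. DDQ with 4 Å molecular sieves in dry CH2Cl2 at 0 °C oxidises the benzylic ether to its oxocarbenium ion, which the neighbouring α-hydroxyl captures to give acetal 10.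

Further compounds
F1 | step 5 | (3R,3aS,6S,6aS)-3,6-bis(3,4-dimethoxyphenyl)-6a-hydroxytetrahydro-1H,3H-furo[3,4-c]furan-1-one | COc1ccc([C@@H]2OC[C@H]3[C@H](c4ccc(OC)c(OC)c4)OC(=O)[C@@]23O)cc1OC
F2 | step 5 | (3R,3aS,6S,6aS)-3,6-bis(3,4-dimethoxyphenyl)-6,6a-dihydroxytetrahydro-1H,3H-furo[3,4-c]furan-1-one | COc1ccc([C@]2(O)OC[C@H]3[C@H](c4ccc(OC)c(OC)c4)OC(=O)[C@@]23O)cc1OC
F3 | step 1 | methyl (S)-4-(3,4-dimethoxyphenyl)-4-hydroxybut-2-ynoate | COC(=O)C#C[C@H](c1ccc(OC)c(OC)c1)O
F4 | step 1 | (R)-5-(3,4-dimethoxyphenyl)furan-2(5H)-one | O=C1C=C[C@H](c2ccc(OC)c(OC)c2)O1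
F5 | step 1 | (3R,4R,5R)-5-(3,4-dimethoxyphenyl)-4-ethenyl-3-hydroxyoxolan-2-one | O=C1[C@H](O)[C@@H](C=C)[C@H](c2ccc(OC)c(OC)c2)O1
F6 | step 4 | (3R,4R,5R)-4-{[(3,4-dimethoxyphenyl)methoxy]methyl}-5-(3,4-dimethoxyphenyl)-3-hydroxyoxolan-2-one | O=C1[C@H](O)[C@@H](COCc2ccc(OC)c(OC)c2)[C@H](c3ccc(OC)c(OC)c3)O1
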